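The other capture product looks easy to count. If it takes one second nucleophile per substrate, the second nucleophile is the limiting reagent of the flask, and 10.0 mM against 20 mM promises 50.0% of the substrate charged.

| flask | substrate | first nucleophile | second nucleophile | remark | time |
|---|---|---|---|---|---|
| winter | 10 mM | 20 mM | 10 mM | run made earlier |  |
| noon | 40 mM | 20 mM | 10 mM | run made earlier |  |
| autumn | 20 mM | 20 mM | 20 mM | run made earlier |  |
| flask | 20 mM | 20.0 mM | 10.0 mM |  | 30 min |

| run | time / min | other capture product / % | target / % | substrate / % |
|---|---|---|---|---|
| winter | 1.33 | 7.1 | 0.6 | 91.3 |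
| winter | 4.00 | 15.6 | 0.7 | 83.4 |
| winter | 6.00 | 18.0 | 0.1 | 80.3 |
| winter | 10.0 | 21.4 | 1.5 | 77.9 |
| winter | 15.0 | 22.5 | 0.5 | 76.7 |
| winter | 20.0 | 22.8 | 0.8 | 76.3 |
| noon | 3.00 | 10.5 | 0.4 | 88.4 |
| noon | 6.00 | 12.6 | 0.4 | 86.4 |
| noon | 10.0 | 13.8 | 0.8 | 84.5 |
| noon | 12.0 | 13.6 | 0.6 | 84.9 |
| noon | 15.0 | 14.0 | 0.8 | 84.9 |
| noon | 20.0 | 13.6 | 0.8 | 85.1 |
| autumn | 1.33 | 12.5 | 0.1 | 86.2 |
| autumn | 2.50 | 20.4 | 0.6 | 79.0 |
| autumn | 5.00 | 27.8 | 0 | 71.0 |
| autumn | 10.0 | 33.2 | 0.7 | 66.0 |
| autumn | 20.0 | 34.2 | 1.1 | 64.6 |

(readings scatter by 0.3 percentage points)



- ratio of other capture product to target at 25 s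
- ratio of other capture product to target at 3.0 min
- ratio of other capture product to target at 30 min
- which of other capture product and target there is more of at 30 min

The earlier runs refuse this count. The winter run promises 100%, yet by 20.0 min its other capture product stands at 22.8%, with 76.3% of the substrate still present. So I suppose that the second nucleophile has two fates: capture, whose rate goes with c(substrate), and a loss that does not. The captured share of its charge is then c(substrate)/(c(substrate) + m). Since c(substrate) falls, I replace its curve by the mean of charge and end. The last readings then give 30.0 mM, 31.2 mM and 31.9 mM for winter, noon and autumn. Within these runs substrate falls by 23.7%, 14.9% and 35.4%, which is no small change, yet the three values lie within 1.90 mM of each other, so here the mean costs little. I carry 31.0 mM as the break-even substrate, the c(substrate) at which second nucleophile is captured as fast as it is lost.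

The count needs c(substrate) far above m. In the flask c(substrate)/m is 0.645, which is the wrong side of that border. Solving the share equation for the flask gives 3.69 mM captured, or 18.4% of the substrate charged. The target readings of the three runs average 0.618%, so I expect a ratio near 29.9 at 30 min. The earliest reading comes after 25 s, so I commit to no early ratio.

The forecast gives 40, 32 and 22, with other capture product ahead, and says “Target stays near noise”; its late ratio lies below mine. The flask gives 4.57, 21.2 and 35.3, with other capture product ahead, at 18.8% against 0.531%.

    first nucleophile + intermediate ⇌ target (K = 45.0 /M, k = 4.20 /M/s)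
    substrate ⇌ intermediate (K = 0.00740, k = 0.0190 /s)
    second nucleophile + intermediate → other capture product (k = 16.0 /M/s)
    second nucleophile → decomposed reagent (k = 0.00340 /s)

I reckoned 6.31 mM of second nucleophile lost, and the flask holds 6.25 mM of decomposed reagent. One reason why other capture product leads in the flask is the back reaction of target to first nucleophile and intermediate: with that back reaction taken away, the ratio at 30 min goes from 35.3 to 0.383, and target leads. The same m, used on the neighbour flask with 40 mM of second nucleophile, gives 61.7% of the substrate charged, and that flask stands at 58.2%.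

Readings and results are calculated with constants of no real substance, and the scatter is random.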